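I began with the easy step, substrate + coupling partner → target, and counted the turnovers it gets in each flask.

all flasks: substrate 5.0 × 10⁻⁴ M; coupling partner 1.50 mM; time 2.5 min

| run | temperature |
|---|---|
| zeta | 80 °C |
| theta | 50 °C |
| eta | 20 °C |

    crystals ⇌ target, rate k1*(cs1 - [target]) while solid is left; crystals form when [target] > cs1 (cs1 = 0.019 mM, k1 = 1.9 /s)
    coupling partner + intermediate A ⇌ intermediate B (K2 = 1800 /M, k2 = 220 /M/s, Ea2 = 41.0 kJ/mol, ΔH2 = −9.00 kJ/mol)
    substrate + target → side product (k3 = 1400 /M/s, Ea3 = 38.0 kJ/mol)
    substrate + coupling partner → target (k4 = 220 /M/s, Ea4 = 52.0 kJ/mol)
    substrate → intermediate A (k5 = 0.017 /s, Ea5 = 91.0 kJ/mol)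
    (constants at 80 °C)

- percent here means substrate units held: one side product counts as two
- what is said of target includes crystals
- crystals is a solid; its amount is given per volume of the solution
- constants are those at 80 °C; use the activation energies and enthalpies for any other temperature

- the flask with the highest amount of target, in percent of the substrate charged ("all alike" if they lie within 1.5 percentage points) (zeta / theta / eta / all alike)
- final target, as a percentage of the substrate charged, in zeta
- final target, as a percentage of the substrate charged, in theta
- final target, as a percentage of the substrate charged, in eta

The coupling partner was charged at 3.00 times the substrate, so I treated the coupling as pseudo-first-order in substrate. At the start in zeta, its rate constant times c(coupling partner) gave 0.330 /s, and multiplying by the run time gave 49.5. I called this the turnover count N, the number of substrate lifetimes the coupling gets in the run.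

Two things slowed the coupling. Cooling to eta divided its constant by 38, which brought N down to 1.32. If each substrate took one partner, c(coupling partner) would end at 1.00 mM, a further factor of 1.50, so I put N for eta between 0.880 and 1.32. The substrate's own fall then shrinks the rate by exp(−N) over the run, so I estimated that 26.7% to 41.5% of the substrate would remain in eta, with the other steps that take substrate uncounted. Zeta stood far above one turnover, so I expected it to finish. N gives no yield, so I committed to one point: eta stops short.

The forecast named theta, with 62% in zeta, 67% in theta and 46% in eta, and held that “about a quarter of the substrate is still unreacted at the end”, which lies below my range.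

The simulation gave theta as best, with 63.5% in zeta, 68.0% in theta and 46.4% in eta. In zeta, half of the coupling's turnover was done by 1.80 s, far shorter than the run, whereas eta took 1.15 min to reach 50 percent conversion, about half of its run. The 24% of substrate left in eta corresponds to a count of 1.44 with every step that takes substrate included, a little above the 1.32 I reckoned for the coupling by itself.

Next I took a neighbouring flask, the same as zeta but with 0.0013 M of substrate. Taking c(coupling partner) at the 0.200 mM that one partner per substrate implies, N is 6.60, so exp(−N) gives an estimate of 0.136% of the substrate remaining. The simulation shows 0% of substrate, with 44.3% as target and 50.1% as side product.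

Its constants are made up.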